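**Strategy.** The bicyclo[3.3.1]nonane-2,4,9-trione is cut at C5–C9, C3–C4 and C1–C8, back to the acyclic ester 10 (a linalyl-type carbonate carrying the C7 stereocentre) and diketene. In one pot the C5 enolate is acetoacetylated by diketene (C5–C9), a Claisen closure forms ring B as a trione that is mirror-symmetric about the C5···C2 axis, and zerovalent palladium makes one of its two equivalent α-carbons (C1) attack the allyl terminus C8, closing ring A. The step exploits this hidden symmetry of ring B and the 1,3-dicarbonyl pairs C9/C2 and C2/C4; C7 alone dictates C1, C5 and C8. Vinyl-to-homoprenyl coupling, bridgehead prenylation and C3 aroylation finish the synthesis.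

Key step: step 7

Numbering used: C1 and C5 are the bridgeheads, C2/C3/C4 the enolised dicarbonyl bridge, C6 the CH2, C7 the prenyl-bearing CH, C8 the methyl/homoprenyl carbon, C9 the bridging carbonyl. Ring A = C1–C8–C7–C6–C5–C9; ring B = C1–C2–C3–C4–C5–C9.

Remarks on the chemistry: 5-methylhex-4-enoic acid and 2,4,5-trihydroxybenzoic acid are taken as purchasable. Compounds 6–10 and 12 are carried as mixtures at the ester α-carbon (later C5) and, from 9 on, at the carbinol carbon (later C8); both centres become trigonal in step 7. Diones are drawn as one enol tautomer.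

**Step 1**
Reactants: 1 5-methylhex-4-enoic acid; 2 (S)-4-benzyl-1,3-oxazolidin-2-one
Product: 3 (S)-4-benzyl-3-(5-methylhex-4-enoyl)-1,3-oxazolidin-2-one
Conditions: PivCl, Et3N, THF, −20 °C; then 2, LiCl, −20 °C to rt
Reagents that add atoms: none
Why: N-acylation of the auxiliary through the mixed pivalic anhydride; no stereocentre is formed.

**Step 2**
Reactants: 3; 4 methyl 2-(bromomethyl)acrylate
Product: 5 methyl (4R)-4-[(4S)-4-benzyl-2-oxo-1,3-oxazolidine-3-carbonyl]-7-methyl-2-methylideneoct-6-enoate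
Conditions: NaHMDS (NaN(SiMe3)2), THF, −78 °C; then 4
Reagents that add atoms: none
Why: Evans asymmetric alkylation, in which the chelated Z-enolate is attacked by the allylic bromide on the face away from the benzyl group, should set the later C7 as R.

**Step 3**
Reactants: 5
Product: 6 methyl (4R)-4-[(4S)-4-benzyl-2-oxo-1,3-oxazolidine-3-carbonyl]-7-methyl-2-(3-methylbut-2-enyl)oct-6-enoate
Conditions: (Me2C=CH)MgBr (2 equiv), CuBr·SMe2 (1 equiv), THF, −78 °C; aq NH4Cl at −78 °C
Reagents that add atoms: 2-methylprop-1-enylmagnesium bromide, CC(C)=C[Mg]Br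
Why: Organocuprate conjugate addition to the 2-substituted acrylate is far faster than attack on the imide and installs the C5 prenyl group, leaving C5 as an inconsequential epimer mixture.

**Step 4**
Reactants: 6
Product: 7 methyl (4R)-4-(ethylsulfanylcarbonyl)-7-methyl-2-(3-methylbut-2-enyl)oct-6-enoate
Conditions: EtSH, n-BuLi, THF, 0 °C
Reagents that add atoms: ethanethiol, CCS
Why: Thiolate transacylation at the exocyclic imide carbonyl should release the auxiliary without touching the methyl ester or epimerising C7.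

**Step 5**
Reactants: 7
Product: 8 methyl (4R)-4-acetyl-7-methyl-2-(3-methylbut-2-enyl)oct-6-enoate
Conditions: Me2CuLi (from MeLi and CuI), Et2O, −78 °C; aq NH4Cl
Reagents that add atoms: lithium dimethylcuprate, [Li+].C[Cu-]C
Why: Ketone synthesis from a thioester and a Gilman cuprate, to which the methyl ester is inert and which is not basic enough to epimerise the α-stereocentre.

**Step 6**
Reactants: 8
Product: 10 methyl (4R)-4-[2-(tert-butoxycarbonyloxy)but-3-en-2-yl]-7-methyl-2-(3-methylbut-2-enyl)oct-6-enoate, via tertiary allylic alcohol 9 (not isolated)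
Conditions: CH2=CHMgBr, CeCl3, THF, −78 °C; then Boc2O, −78 °C to rt
Reagents that add atoms: vinylmagnesium bromide, C=C[Mg]Br; di-tert-butyl dicarbonate, CC(C)(C)OC(=O)OC(=O)OC(C)(C)C
Why: Cerium-assisted 1,2-addition to the ketone (far more electrophilic than the ester) and in-flask acylation of the tertiary alkoxide give the linalyl-type carbonate, whose new carbinol centre is erased in step 7.

**Step 7**
Reactants: 10; 11 diketene
Product: 14 (1R,5S,7R,8S)-8-ethenyl-4-hydroxy-8-methyl-5,7-bis(3-methylbut-2-enyl)bicyclo[3.3.1]non-3-ene-2,9-dione, via acetoacetylated ester 12 (not isolated), via monocyclic trione 13 (not isolated)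
Conditions: LDA (LiN(iPr)2, 1.05 equiv), THF, −78 °C; diketene; LDA (2.2 equiv), −78 to 0 °C; Pd(PPh3)4 (5 mol %), 0 to 40 °C; aq NH4Cl
Reagents that add atoms: none
Why: LDA forms the C5 ester enolate, which opens diketene at its carbonyl carbon (C5–C9), and the second charge of LDA gives the acetoacetyl dianion whose terminal carbon C3 attacks the C4 ester in a 6-exo-trig Claisen closure of ring B, giving the mirror-symmetric trione 13 as its dianion. Pd(PPh3)4 then ionises the tertiary allylic carbonate and one α-carbon of the trione attacks the more substituted π-allyl terminus C8 anti to palladium, a 6-exo Tsuji–Trost closure of ring A through a chair (C1–C8); the eight-membered alternative through the CH2 terminus is disfavoured and O-allylation is reversible under the catalyst. The closest known reactions are the acetoacetylation of lithium enolates with diketene followed by intramolecular capture, dianion Claisen cyclisations to cyclohexane-1,3,5-triones, palladium-catalysed cyclisations of 1,3-dicarbonyls onto allyl termini that give vinyl-bearing quaternary carbons, and the cation-type closure of dearomatised acylphloroglucinols at C8. C7 (R) is the only stereocentre of 13: of the two α-carbons flanking C2 only the one that reaches C8 through a chair with the C7 prenyl group equatorial should react, which fixes C1 (R) and C5 (S) together and gives the exo relationship of ring B and the C7 prenyl group. At C8 the bulky allyl–palladium unit should take the equatorial site (the complex can change face by π–σ–π exchange), so that vinyl ends equatorial and methyl axial (8S). The step needs C- over O-acylation at the hindered C5 enolate and no acyl transfer from the carbonate, which the absence of other acidic C–H bonds in 10 and the hindered di-tertiary carbonate are meant to secure.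

**Step 8**
Reactants: 14
Product: 15 (1R,5S,7R,8S)-8-ethenyl-4-methoxy-8-methyl-5,7-bis(3-methylbut-2-enyl)bicyclo[3.3.1]non-3-ene-2,9-dione
Conditions: Me2SO4, K2CO3, acetone, rt
Reagents that add atoms: dimethyl sulfate, COS(=O)(=O)OC
Why: O-alkylation of the vinylogous acid with a hard electrophile; the 4-methoxy isomer (C2 carbonyl next to the bridgehead C1–H) is the one needed, and any 2-methoxy isomer is separated and can be returned to 14 by hydrolysis.

**Step 9**
Reactants: 15
Product: 17 (1R,5S,7R,8S)-4-methoxy-8-methyl-5,7-bis(3-methylbut-2-enyl)-8-(4-methylpent-3-enyl)bicyclo[3.3.1]non-3-ene-2,9-dione, via B-alkyl-9-BBN borane 16 (not isolated)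
Conditions: 9-BBN, THF, rt to 40 °C; then Me2C=CHBr, PdCl2(dppf), AsPh3, Cs2CO3, DMF/H2O, rt to 50 °C
Reagents that add atoms: 1-bromo-2-methylprop-1-ene, CC(C)=CBr; 9-BBN, [BH]1C2CCCC1CCC2 (its boron is carried only by 16)
Why: Anti-Markovnikov hydroboration of the only monosubstituted alkene (the trisubstituted prenyl alkenes react far more slowly) followed by B-alkyl Suzuki–Miyaura coupling builds the 4-methylpent-3-enyl chain without touching C8.

**Step 10**
Reactants: 17
Product: 18 (1R,5S,7R,8S)-4-methoxy-8-methyl-1,5,7-tris(3-methylbut-2-enyl)-8-(4-methylpent-3-enyl)bicyclo[3.3.1]non-3-ene-2,9-dione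
Conditions: LDA, THF, −78 °C; prenyl bromide, −78 to 0 °C
Reagents that add atoms: prenyl bromide, CC(C)=CCBr
Why: Bridgehead lithiation–alkylation, in which LDA removes the C1–H flanked by the C9 and C2 carbonyls and the carbanion is prenylated with retention, the only outcome the bicycle allows.

**Step 11**
Reactants: 19 2,4,5-trihydroxybenzoic acid
Product: 20 tert-butyldimethylsilyl 2,4,5-tris(tert-butyldimethylsilyloxy)benzoate
Conditions: TBSCl (4.5 equiv), imidazole, DMF, rt
Reagents that add atoms: tert-butyldimethylsilyl chloride, CC(C)(C)[Si](C)(C)Cl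
Why: Exhaustive silylation protects the three phenols of the electron-rich arene for the organolithium step and activates the acid as its silyl ester.

**Step 12**
Reactants: 20
Product: 21 2,4,5-tris(tert-butyldimethylsilyloxy)benzoyl chloride
Conditions: (COCl)2, DMF (cat.), CH2Cl2, 0 °C to rt
Reagents that add atoms: oxalyl chloride, O=C(Cl)C(=O)Cl
Why: Silyl esters are converted directly into acid chlorides by Vilsmeier-type activation under neutral conditions that keep the aryl silyl ethers.

**Step 13**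
Reactants: 18; 21
Product: 22 (1S,5S,7R,8S)-3-[2,4,5-tris(tert-butyldimethylsilyloxy)benzoyl]-4-methoxy-8-methyl-1,5,7-tris(3-methylbut-2-enyl)-8-(4-methylpent-3-enyl)bicyclo[3.3.1]non-3-ene-2,9-dione
Conditions: LiTMP (lithium 2,2,6,6-tetramethylpiperidide), THF, −78 °C; then 21
Reagents that add atoms: none
Why: Vinyl lithiation at C3 of the vinylogous ester (no bridgehead hydrogen is left) and C-acylation by the aroyl chloride; no stereocentre is affected.

**Step 14**
Reactants: 22
Product: 23 (1S,5S,7R,8S)-4-hydroxy-8-methyl-1,5,7-tris(3-methylbut-2-enyl)-8-(4-methylpent-3-enyl)-3-(2,4,5-trihydroxybenzoyl)bicyclo[3.3.1]non-3-ene-2,9-dione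
Conditions: LiOH·H2O, degassed dioxane/H2O, 90 °C under argon; then cold dilute HCl to pH 4
Reagents that add atoms: lithium hydroxide (water), [Li+].[OH-]
Why: Hydroxide addition–elimination at C4 cleaves the vinylogous methyl ester and hydroxide attack at silicon frees the three phenols, under non-acidic conditions that spare the prenyl groups and all four stereocentres.

**Compound list**

1 | 5-methylhex-4-enoic acid | CC(C)=CCCC(=O)O | starting material
2 | (S)-4-benzyl-1,3-oxazolidin-2-one | O=C1N[C@@H](Cc2ccccc2)CO1 | starting material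
3 | (S)-4-benzyl-3-(5-methylhex-4-enoyl)-1,3-oxazolidin-2-one | CC(C)=CCCC(=O)N1[C@@H](Cc2ccccc2)COC1=O | intermediate
4 | methyl 2-(bromomethyl)acrylate | C=C(CBr)C(=O)OC | starting material
5 | methyl (4R)-4-[(4S)-4-benzyl-2-oxo-1,3-oxazolidine-3-carbonyl]-7-methyl-2-methylideneoct-6-enoate | C=C(C[C@@H](CC=C(C)C)C(=O)N1[C@@H](Cc2ccccc2)COC1=O)C(=O)OC | intermediate
6 | methyl (4R)-4-[(4S)-4-benzyl-2-oxo-1,3-oxazolidine-3-carbonyl]-7-methyl-2-(3-methylbut-2-enyl)oct-6-enoate (C2 epimers) | COC(=O)C(CC=C(C)C)C[C@@H](CC=C(C)C)C(=O)N1[C@@H](Cc2ccccc2)COC1=O | intermediate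
7 | methyl (4R)-4-(ethylsulfanylcarbonyl)-7-methyl-2-(3-methylbut-2-enyl)oct-6-enoate | COC(=O)C(CC=C(C)C)C[C@@H](CC=C(C)C)C(=O)SCC | intermediate
8 | methyl (4R)-4-acetyl-7-methyl-2-(3-methylbut-2-enyl)oct-6-enoate | COC(=O)C(CC=C(C)C)C[C@@H](CC=C(C)C)C(C)=O | intermediate
9 | methyl (4R)-4-(2-hydroxybut-3-en-2-yl)-7-methyl-2-(3-methylbut-2-enyl)oct-6-enoate (tertiary allylic alcohol) | COC(=O)C(CC=C(C)C)C[C@@H](CC=C(C)C)C(C)(O)C=C | intermediate (not isolated)
10 | methyl (4R)-4-[2-(tert-butoxycarbonyloxy)but-3-en-2-yl]-7-methyl-2-(3-methylbut-2-enyl)oct-6-enoate | COC(=O)C(CC=C(C)C)C[C@@H](CC=C(C)C)C(C)(OC(=O)OC(C)(C)C)C=C | intermediate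
11 | diketene (4-methylideneoxetan-2-one) | C=C1CC(=O)O1 | starting material
12 | methyl (4R)-4-[2-(tert-butoxycarbonyloxy)but-3-en-2-yl]-7-methyl-2-(3-methylbut-2-enyl)-2-(3-oxobutanoyl)oct-6-enoate (acetoacetylated ester) | COC(=O)C(CC=C(C)C)(C(=O)CC(C)=O)C[C@@H](CC=C(C)C)C(C)(OC(=O)OC(C)(C)C)C=C | intermediate (not isolated)
13 | 2-{(2R)-2-[2-(tert-butoxycarbonyloxy)but-3-en-2-yl]-5-methylhex-4-enyl}-2-(3-methylbut-2-enyl)cyclohexane-1,3,5-trione (monocyclic trione) | O=C1CC(=O)CC(=O)C1(CC=C(C)C)C[C@@H](CC=C(C)C)C(C)(OC(=O)OC(C)(C)C)C=C | intermediate (not isolated)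
14 | (1R,5S,7R,8S)-8-ethenyl-4-hydroxy-8-methyl-5,7-bis(3-methylbut-2-enyl)bicyclo[3.3.1]non-3-ene-2,9-dione | C=C[C@@]1(C)[C@H](CC=C(C)C)C[C@]2(CC=C(C)C)C(=O)[C@H]1C(=O)C=C2O | intermediate
15 | (1R,5S,7R,8S)-8-ethenyl-4-methoxy-8-methyl-5,7-bis(3-methylbut-2-enyl)bicyclo[3.3.1]non-3-ene-2,9-dione | C=C[C@@]1(C)[C@H](CC=C(C)C)C[C@]2(CC=C(C)C)C(=O)[C@H]1C(=O)C=C2OC | intermediate
16 | 9-{2-[(1R,5S,7R,8S)-4-methoxy-8-methyl-5,7-bis(3-methylbut-2-enyl)-2,9-dioxobicyclo[3.3.1]non-3-en-8-yl]ethyl}-9-borabicyclo[3.3.1]nonane (B-alkyl-9-BBN borane) | C1CC2CCCC(C1)B2CC[C@@]3(C)[C@H](CC=C(C)C)C[C@]4(CC=C(C)C)C(=O)[C@H]3C(=O)C=C4OC | intermediate (not isolated)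
17 | (1R,5S,7R,8S)-4-methoxy-8-methyl-5,7-bis(3-methylbut-2-enyl)-8-(4-methylpent-3-enyl)bicyclo[3.3.1]non-3-ene-2,9-dione | CC(C)=CCC[C@@]1(C)[C@H](CC=C(C)C)C[C@]2(CC=C(C)C)C(=O)[C@H]1C(=O)C=C2OC | intermediate
18 | (1R,5S,7R,8S)-4-methoxy-8-methyl-1,5,7-tris(3-methylbut-2-enyl)-8-(4-methylpent-3-enyl)bicyclo[3.3.1]non-3-ene-2,9-dione | CC(C)=CCC[C@@]1(C)[C@H](CC=C(C)C)C[C@]2(CC=C(C)C)C(=O)[C@@]1(CC=C(C)C)C(=O)C=C2OC | intermediate
19 | 2,4,5-trihydroxybenzoic acid | O=C(O)c1cc(O)c(O)cc1O | starting material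
20 | tert-butyldimethylsilyl 2,4,5-tris(tert-butyldimethylsilyloxy)benzoate | CC(C)(C)[Si](C)(C)OC(=O)c1cc(O[Si](C)(C)C(C)(C)C)c(O[Si](C)(C)C(C)(C)C)cc1O[Si](C)(C)C(C)(C)C | intermediate
21 | 2,4,5-tris(tert-butyldimethylsilyloxy)benzoyl chloride | O=C(Cl)c1cc(O[Si](C)(C)C(C)(C)C)c(O[Si](C)(C)C(C)(C)C)cc1O[Si](C)(C)C(C)(C)C | intermediate
22 | (1S,5S,7R,8S)-3-[2,4,5-tris(tert-butyldimethylsilyloxy)benzoyl]-4-methoxy-8-methyl-1,5,7-tris(3-methylbut-2-enyl)-8-(4-methylpent-3-enyl)bicyclo[3.3.1]non-3-ene-2,9-dione | CC(C)=CCC[C@@]1(C)[C@H](CC=C(C)C)C[C@]2(CC=C(C)C)C(=O)[C@@]1(CC=C(C)C)C(=O)C(C(=O)c1cc(O[Si](C)(C)C(C)(C)C)c(O[Si](C)(C)C(C)(C)C)cc1O[Si](C)(C)C(C)(C)C)=C2OC | intermediate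
23 | (1S,5S,7R,8S)-4-hydroxy-8-methyl-1,5,7-tris(3-methylbut-2-enyl)-8-(4-methylpent-3-enyl)-3-(2,4,5-trihydroxybenzoyl)bicyclo[3.3.1]non-3-ene-2,9-dione | CC(C)=CCC[C@@]1(C)[C@H](CC=C(C)C)C[C@]2(CC=C(C)C)C(=O)[C@@]1(CC=C(C)C)C(=O)C(C(=O)c1cc(O)c(O)cc1O)=C2O | target

**Totals and risks**

Total step count: 14. Longest linear sequence: 12 steps (steps 1–10, 13, 14); steps 11–12 are the aroyl chloride branch.

Steps most likely to fail:

1. Step 7. The C5 enolate may take the tert-butoxycarbonyl group from the neighbouring carbonate instead of reacting with diketene. In the last stage the palladium π-allyl complex may be captured at oxygen without funnelling to carbon, or with poor facial discrimination at C8. The fallback sets out from ketone 8 and comes back at 14. Vinylmagnesium bromide/CeCl3 followed by TESOTf/2,6-lutidine gives methyl (4R)-7-methyl-2-(3-methylbut-2-enyl)-4-[2-(triethylsilyloxy)but-3-en-2-yl]oct-6-enoate F1, which carries no acyl donor. The LDA/diketene/LDA sequence is stopped after the Claisen stage and 2-{(2R)-5-methyl-2-[2-(triethylsilyloxy)but-3-en-2-yl]hex-4-enyl}-2-(3-methylbut-2-enyl)cyclohexane-1,3,5-trione F2 is isolated. Formic acid at room temperature then ionises the tertiary allylic silyl ether to the allyl cation, which the enol carbon should capture at C8 through the same chair, an acid-mediated cation cyclisation of a dearomatised phloroglucinol-type trione, giving 14.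

2. Step 10. Alkylation of the pyramidal bridgehead carbanion next to the quaternary C8 may be slow, so that SN2′ attack or elimination on prenyl bromide and proton return take over. The fallback sets out from 17 and comes back at 18. LDA and the smaller, more reactive allyl bromide give (1R,5S,7R,8S)-4-methoxy-8-methyl-5,7-bis(3-methylbut-2-enyl)-8-(4-methylpent-3-enyl)-1-(prop-2-enyl)bicyclo[3.3.1]non-3-ene-2,9-dione F3. Cross-metathesis with 2-methyl-2-butene and second-generation Grubbs catalyst then turns the allyl into the prenyl group, the trisubstituted alkenes already present exchanging only degenerately, to give 18.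

3. Step 13. C-acylation of the hindered C3 vinyl-lithium by the bulky ortho-silyloxy aroyl chloride may be slower than proton transfer, returning 18. The fallback sets out from 18 and comes back at 22. Commercial 2,4,5-trihydroxybenzaldehyde is silylated (TBSCl, imidazole) to 2,4,5-tris(tert-butyldimethylsilyloxy)benzaldehyde F4. Its addition to the C3-lithiated 18 (LiTMP, THF, −78 °C) gives the carbinol (1S,5S,7R,8S)-3-{hydroxy[2,4,5-tris(tert-butyldimethylsilyloxy)phenyl]methyl}-4-methoxy-8-methyl-1,5,7-tris(3-methylbut-2-enyl)-8-(4-methylpent-3-enyl)bicyclo[3.3.1]non-3-ene-2,9-dione F5 as an epimer mixture. Dess–Martin periodinane oxidation then gives 22.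

**Further compounds**

F1 | step 7 | methyl (4R)-7-methyl-2-(3-methylbut-2-enyl)-4-[2-(triethylsilyloxy)but-3-en-2-yl]oct-6-enoate | COC(=O)C(CC=C(C)C)C[C@@H](CC=C(C)C)C(C)(O[Si](CC)(CC)CC)C=C
F2 | step 7 | 2-{(2R)-5-methyl-2-[2-(triethylsilyloxy)but-3-en-2-yl]hex-4-enyl}-2-(3-methylbut-2-enyl)cyclohexane-1,3,5-trione | O=C1CC(=O)CC(=O)C1(CC=C(C)C)C[C@@H](CC=C(C)C)C(C)(O[Si](CC)(CC)CC)C=C
F3 | step 10 | (1R,5S,7R,8S)-4-methoxy-8-methyl-5,7-bis(3-methylbut-2-enyl)-8-(4-methylpent-3-enyl)-1-(prop-2-enyl)bicyclo[3.3.1]non-3-ene-2,9-dione | CC(C)=CCC[C@@]1(C)[C@H](CC=C(C)C)C[C@]2(CC=C(C)C)C(=O)[C@@]1(CC=C)C(=O)C=C2OC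
F4 | step 13 | 2,4,5-tris(tert-butyldimethylsilyloxy)benzaldehyde | O=Cc1cc(O[Si](C)(C)C(C)(C)C)c(O[Si](C)(C)C(C)(C)C)cc1O[Si](C)(C)C(C)(C)C
F5 | step 13 | (1S,5S,7R,8S)-3-{hydroxy[2,4,5-tris(tert-butyldimethylsilyloxy)phenyl]methyl}-4-methoxy-8-methyl-1,5,7-tris(3-methylbut-2-enyl)-8-(4-methylpent-3-enyl)bicyclo[3.3.1]non-3-ene-2,9-dione | CC(C)=CCC[C@@]1(C)[C@H](CC=C(C)C)C[C@]2(CC=C(C)C)C(=O)[C@@]1(CC=C(C)C)C(=O)C(C(O)c1cc(O[Si](C)(C)C(C)(C)C)c(O[Si](C)(C)C(C)(C)C)cc1O[Si](C)(C)C(C)(C)C)=C2OC
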